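The 4-methylfuran-2(5H)-one ring (O1, C2=O, C3H, C4–CH3, C5H) is disconnected at C4–C5 and C2–C3. The key step exploits the C5–O1–C2(=O) unit: pre-formed as the N,N-diisopropylcarbamate of a primary homoallylic alcohol, it directs sparteine-mediated lithiation at C5 and later supplies the lactone carbonyl, while C3, C4 and the methyl group come from propyne. Lithiation, exchange to copper, syn-carbocupration of propyne and 1,4-carbamoyl shift form both bonds in one operation and set (R)-C5; acid closes the lactone. The precursor, an acetal-masked, silylated labdane carbamate, comes from (+)-larixol, whose 6α-hydroxyl directs oxidation of the 4α-methyl group.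

Key step: step 11

Assumption: (+)-larixol is taken as a commercial starting material, and the 6α-hydroxy-18-aldehyde of the target is the ring-chain tautomer of its 6α,18-lactol, so hydrolysis of the lactol acetal in the last step delivers the target as drawn.

Names use labdane numbering (normal series: 5α-H, 9α-H, 10β-CH3). Compounds 6–23 are carried as mixtures of C18 anomers; that centre disappears in step 12.

Step 1
Reactants: 1 (+)-larixol
Product: 2 6α-hydroxy-14,15-dinorlabd-8(17)-en-13-one
Conditions: KMnO4, BnEt3NCl, CH2Cl2, 0 → 20 °C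
Reagents that add atoms: none
Why: Permanganate degradation of a vinyl carbinol (dihydroxylation, then glycol cleavage) to the methyl ketone is established for 13-hydroxylabd-14-enes, the monosubstituted alkene reacting ahead of the hindered exocyclic methylene and the hindered 6α-hydroxyl; no stereocentre is formed.

Step 2
Reactants: 2 6α-hydroxy-14,15-dinorlabd-8(17)-en-13-one
Product: 3 13-oxo-14,15-dinorlabd-8(17)-en-6α-yl nitrite
Conditions: NOCl, pyridine, −25 °C
Reagents that add atoms: nitrosyl chloride, ClN=O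
Why: O-Nitrosation of the only hydroxyl group (nitrite ester formation) should be much faster in cold pyridine than addition of NOCl to the hindered 1,1-disubstituted alkene, and it installs the radical precursor for the next step.

Step 3
Reactants: 3 13-oxo-14,15-dinorlabd-8(17)-en-6α-yl nitrite
Product: 5 6α-hydroxy-18-(hydroxyimino)-14,15-dinorlabd-8(17)-en-13-one, via C-nitroso compound 4 (not isolated)
Conditions: hν (365 nm), toluene, 10 °C; then i-PrOH, 60 °C
Reagents that add atoms: none
Why: Barton nitrite photolysis: the 6α-alkoxy radical abstracts hydrogen by a 1,5-shift from the only δ-C–H within reach, the equatorial 4α-methyl group lying parallel to the equatorial 6α-oxygen, NO recombines at C18 and the nitroso compound tautomerises to the oxime, so C4 becomes stereogenic with the oxidised carbon α by geometry alone.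

Step 4
Reactants: 5 6α-hydroxy-18-(hydroxyimino)-14,15-dinorlabd-8(17)-en-13-one
Product: 7 6α,18-epoxy-18-methoxy-14,15-dinorlabd-8(17)-en-13-one, via lactol 6 (not isolated)
Conditions: OHC–CO2H (aq.), THF, 23 °C; then MeOH, PPTS, 23 °C
Reagents that add atoms: methanol, CO (water, O, supplies only the hydroxyl oxygen of intermediate 6)
Why: Transoximation to glyoxylic acid frees the aldehyde, which the 6α-hydroxyl captures as the five-membered lactol, and Fischer-type acetalisation then gives the methyl acetal, which masks both aldehyde and 6-OH against the bases and organometallics ahead.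

Step 5
Reactants: 7 6α,18-epoxy-18-methoxy-14,15-dinorlabd-8(17)-en-13-one
Product: 9 6α,18-epoxy-18-methoxy-15,16-dinorlabd-8(17)-en-13-yne, via enol phosphate 8 (not isolated)
Conditions: LDA, THF, −78 °C; ClP(O)(OEt)2; LDA (2.5 equiv), −78 → 20 °C
Reagents that add atoms: none
Why: One-pot methyl ketone to terminal alkyne conversion: kinetic deprotonation on the methyl side, O-phosphorylation and base-induced β-elimination of the terminal enol phosphate, with acetal and exocyclic alkene inert to LDA.

Step 6
Reactants: 9 6α,18-epoxy-18-methoxy-15,16-dinorlabd-8(17)-en-13-yne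
Product: 10 6α,18:8α,17-diepoxy-18-methoxy-15,16-dinorlabd-13-yne
Conditions: m-CPBA, NaHCO3, CH2Cl2, 0 °C
Reagents that add atoms: m-chloroperbenzoic acid, O=C(OO)c1cccc(Cl)c1
Why: Prilezhaev epoxidation is selective for the 1,1-disubstituted alkene over the terminal alkyne and should occur on the α face, anti to the axial 10β-methyl group, which sets C8 with oxygen α.

Step 7
Reactants: 10 6α,18:8α,17-diepoxy-18-methoxy-15,16-dinorlabd-13-yne
Product: 11 6α,18-epoxy-18-methoxy-15,16-dinorlabd-13-yn-8α-ol
Conditions: LiAlH4, THF, 0 → 50 °C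
Reagents that add atoms: none
Why: Hydride opens the spiro-epoxide at its CH2 carbon (SN2), leaving the C8–O bond intact and so delivering the 8α-hydroxy-8β-methyl arrangement, while alkyne and acetal are untouched.

Step 8
Reactants: 11 6α,18-epoxy-18-methoxy-15,16-dinorlabd-13-yn-8α-ol; 12 oxirane
Product: 14 (13E)-6α,18-epoxy-15-(hydroxymethyl)-18-methoxylabd-13-en-8α-ol, via alkenylalane 13 (not isolated)
Conditions: Me3Al, Cp2ZrCl2 (20 mol %), H2O (1 equiv), CH2Cl2, −23 °C; evaporate; n-BuLi, THF, −78 °C; oxirane, −78 → 0 °C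
Reagents that add atoms: trimethylaluminium, C[Al](C)C; oxirane (12), C1CO1
Why: Zirconium-catalysed syn-carboalumination (Negishi) puts methyl on the internal and aluminium on the terminal alkyne carbon, which fixes the E geometry, and the derived alanate opens oxirane to the homoallylic alcohol; the water-accelerated low-temperature variant is chosen to spare the acetal, and the tertiary hydroxyl is carried as its aluminium alkoxide.

Step 9
Reactants: 14 (13E)-6α,18-epoxy-15-(hydroxymethyl)-18-methoxylabd-13-en-8α-ol; 15 N,N-diisopropylcarbamoyl chloride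
Product: 16 primary N,N-diisopropylcarbamate of 14
Conditions: Et3N, CH2Cl2, reflux
Reagents that add atoms: N,N-diisopropylcarbamoyl chloride (15), CC(C)N(C(C)C)C(Cl)=O
Why: Carbamoylation of the primary alcohol with the hindered carbamoyl chloride leaves the tertiary 8α-hydroxyl untouched and installs the group that will direct lithiation and later supply the lactone carbonyl.

Step 10
Reactants: 16 primary N,N-diisopropylcarbamate of 14
Product: 17 8-O-trimethylsilyl ether of 16
Conditions: N-(trimethylsilyl)imidazole, CH2Cl2, 40 °C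
Reagents that add atoms: N-(trimethylsilyl)imidazole, C[Si](C)(C)n1ccnc1
Why: Silylation of the tertiary alcohol under neutral, Lewis-acid-free conditions, which spare the acetal, removes the last acidic proton before the organolithium step.

Step 11
Reactants: 17 8-O-trimethylsilyl ether of 16; 18 propyne
Product: 23 8-O-trimethylsilyl 6α,18-methyl acetal of the target butenolide, via lithiated carbamate 19 (not isolated), via alkylcopper 20 (not isolated), via alkenylcopper 21 (not isolated), via hydroxy amide 22 (not isolated)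
Conditions: s-BuLi, (−)-sparteine, Et2O, −78 °C; MgBr2·OEt2, then CuBr·SMe2, −78 → −45 °C; propyne, −45 → 0 °C; aq. NH4Cl; then CSA, CH2Cl2, 23 °C
Reagents that add atoms: propyne (18), CC#C
Why: Proposed new method: s-BuLi/(−)-sparteine removes the pro-S hydrogen next to the carbamate oxygen (carbamate-directed asymmetric α-lithiation, a known type), and exchange to magnesium and then monovalent copper with retention gives a configurationally stable α-(carbamoyloxy)alkylcopper, a class known to allylate and to add to activated alkynes with retention. syn-Carbocupration of propyne, the closest known type being the addition of alkylcopper–MgBr2 reagents to 1-alkynes, should put the alkyl group on the internal carbon and copper on the terminal carbon cis to it, which forms C4–C5 with retention, so that the (R) configuration at C5 is controlled by the sparteine complex alone. The alkenyl–copper carbon, held next to the carbamate carbonyl, then adds to it through a five-membered 5-exo-trig transition state (closest known type: anionic 1,4-O→C carbamoyl shift, the homo-Fries rearrangement), which forms C2–C3; the tetrahedral intermediate opens to the (Z)-γ-oxido enamide 22. CSA finally closes the furanone ring by 5-exo-trig N→O acyl transfer with loss of diisopropylamine, possible only because the syn addition has placed the amide cis to C5. The step needs α- rather than allylic deprotonation (secured by precoordination to the carbamate), addition to propyne rather than its deprotonation and with the stated regiochemistry (secured by the magnesium-containing organocopper in Et2O), and survival of acetal and silyl ether (no protic or strong Lewis acid before the CSA stage).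

Step 12
Reactants: 23 8-O-trimethylsilyl 6α,18-methyl acetal of the target butenolide
Product: 24 6α,8α-dihydroxy-15-[(2R)-3-methyl-5-oxo-2,5-dihydrofuran-2-yl]labd-13(E)-en-18-al (CNP0143336.1)
Conditions: AcOH/THF/H2O (3:1:1), 40 °C
Reagents that add atoms: water, O
Why: Mild aqueous acid cleaves the tertiary silyl ether and hydrolyses the methyl acetal to the lactol, the ring-chain tautomer of the 6α-hydroxy-18-aldehyde, while being too weak to protonate the 13(14)-alkene (which would invite 8,13-ether formation) or to disturb the butenolide.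

Compound list
1 | (+)-larixol, (13S)-labda-8(17),14-diene-6α,13-diol | C=C[C@@](C)(O)CC[C@@H]1[C@@]2(C)CCCC(C)(C)[C@@H]2[C@@H](O)CC1=C | starting material
2 | 6α-hydroxy-14,15-dinorlabd-8(17)-en-13-one | CC(=O)CC[C@@H]1[C@@]2(C)CCCC(C)(C)[C@@H]2[C@@H](O)CC1=C | intermediate
3 | 13-oxo-14,15-dinorlabd-8(17)-en-6α-yl nitrite | CC(=O)CC[C@@H]1[C@@]2(C)CCCC(C)(C)[C@@H]2[C@@H](ON=O)CC1=C | intermediate
4 | 6α-hydroxy-18-nitroso-14,15-dinorlabd-8(17)-en-13-one (monomer, in equilibrium with its dimer) | CC(=O)CC[C@@H]1[C@@]2(C)CCC[C@@](C)(CN=O)[C@@H]2[C@@H](O)CC1=C | intermediate (not isolated)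
5 | 6α-hydroxy-18-(hydroxyimino)-14,15-dinorlabd-8(17)-en-13-one (oxime geometry not defined) | CC(=O)CC[C@@H]1[C@@]2(C)CCC[C@@](C)(C=NO)[C@@H]2[C@@H](O)CC1=C | intermediate
6 | 6α,18-epoxy-18-hydroxy-14,15-dinorlabd-8(17)-en-13-one (lactol, C18 anomers) | CC(=O)CC[C@@H]1[C@@]2(C)CCC[C@@](C)(C3O)[C@@H]2[C@@H](O3)CC1=C | intermediate (not isolated)
7 | 6α,18-epoxy-18-methoxy-14,15-dinorlabd-8(17)-en-13-one (C18 anomers) | CC(=O)CC[C@@H]1[C@@]2(C)CCC[C@@](C)(C3OC)[C@@H]2[C@@H](O3)CC1=C | intermediate
8 | diethyl 6α,18-epoxy-18-methoxy-14,15-dinorlabda-8(17),13(16)-dien-13-yl phosphate | C=C(OP(=O)(OCC)OCC)CC[C@@H]1[C@@]2(C)CCC[C@@](C)(C3OC)[C@@H]2[C@@H](O3)CC1=C | intermediate (not isolated)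
9 | 6α,18-epoxy-18-methoxy-15,16-dinorlabd-8(17)-en-13-yne | C#CCC[C@@H]1[C@@]2(C)CCC[C@@](C)(C3OC)[C@@H]2[C@@H](O3)CC1=C | intermediate
10 | 6α,18:8α,17-diepoxy-18-methoxy-15,16-dinorlabd-13-yne | C#CCC[C@@H]1[C@@]2(C)CCC[C@@](C)(C3OC)[C@@H]2[C@@H](O3)C[C@@]1(C4)O4 | intermediate
11 | 6α,18-epoxy-18-methoxy-15,16-dinorlabd-13-yn-8α-ol | C#CCC[C@@H]1[C@@]2(C)CCC[C@@](C)(C3OC)[C@@H]2[C@@H](O3)C[C@@]1(C)O | intermediate
12 | oxirane | C1CO1 | starting material
13 | (13E)-alkenyl(dimethyl)alane of 11, 8-O-dimethylaluminium alkoxide (Al and new methyl cis) | C[Al](C)/C=C(\C)CC[C@@H]1[C@@]2(C)CCC[C@@](C)(C3OC)[C@@H]2[C@@H](O3)C[C@@]1(C)O[Al](C)C | intermediate (not isolated)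
14 | (13E)-6α,18-epoxy-15-(hydroxymethyl)-18-methoxylabd-13-en-8α-ol | OCC/C=C(\C)CC[C@@H]1[C@@]2(C)CCC[C@@](C)(C3OC)[C@@H]2[C@@H](O3)C[C@@]1(C)O | intermediate
15 | N,N-diisopropylcarbamoyl chloride | CC(C)N(C(C)C)C(Cl)=O | starting material
16 | primary N,N-diisopropylcarbamate of 14 | CC(C)N(C(C)C)C(=O)OCC/C=C(\C)CC[C@@H]1[C@@]2(C)CCC[C@@](C)(C3OC)[C@@H]2[C@@H](O3)C[C@@]1(C)O | intermediate
17 | 8-O-trimethylsilyl ether of 16 | CC(C)N(C(C)C)C(=O)OCC/C=C(\C)CC[C@@H]1[C@@]2(C)CCC[C@@](C)(C3OC)[C@@H]2[C@@H](O3)C[C@@]1(C)O[Si](C)(C)C | intermediate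
18 | propyne | CC#C | starting material
19 | (S)-α-lithio carbamate of 17 (sparteine complex) | CC(C)N(C(C)C)C(=O)O[C@@H]([Li])C/C=C(\C)CC[C@@H]1[C@@]2(C)CCC[C@@](C)(C3OC)[C@@H]2[C@@H](O3)C[C@@]1(C)O[Si](C)(C)C | intermediate (not isolated)
20 | α-(carbamoyloxy)alkylcopper from 19 (MgBr2 complex, configuration retained) | CC(C)N(C(C)C)C(=O)O[C@@H]([Cu])C/C=C(\C)CC[C@@H]1[C@@]2(C)CCC[C@@](C)(C3OC)[C@@H]2[C@@H](O3)C[C@@]1(C)O[Si](C)(C)C | intermediate (not isolated)
21 | alkenylcopper from syn addition of 20 to propyne (Cu cis to the carbamate-bearing carbon) | CC(C)N(C(C)C)C(=O)O[C@@H](/C(C)=C\[Cu])C/C=C(\C)CC[C@@H]1[C@@]2(C)CCC[C@@](C)(C3OC)[C@@H]2[C@@H](O3)C[C@@]1(C)O[Si](C)(C)C | intermediate (not isolated)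
22 | (2Z,4R)-4-hydroxy-3-methyl-N,N-diisopropylalk-2-enamide from 1,4-carbamoyl shift (shown protonated) | CC(C)N(C(C)C)C(=O)/C=C(/C)[C@H](O)C/C=C(\C)CC[C@@H]1[C@@]2(C)CCC[C@@](C)(C3OC)[C@@H]2[C@@H](O3)C[C@@]1(C)O[Si](C)(C)C | intermediate (not isolated)
23 | (13E)-6α,18-epoxy-18-methoxy-15-[(2R)-3-methyl-5-oxo-2,5-dihydrofuran-2-yl]-8α-(trimethylsilyloxy)labd-13-ene | CC1=CC(=O)O[C@@H]1C/C=C(\C)CC[C@@H]1[C@@]2(C)CCC[C@@](C)(C3OC)[C@@H]2[C@@H](O3)C[C@@]1(C)O[Si](C)(C)C | intermediate
24 | 6α,8α-dihydroxy-15-[(2R)-3-methyl-5-oxo-2,5-dihydrofuran-2-yl]labd-13(E)-en-18-al (CNP0143336.1) | CC1=CC(=O)O[C@@H]1C/C=C(\C)CC[C@@H]1[C@@]2(C)CCC[C@@](C)(C=O)[C@@H]2[C@@H](O)C[C@@]1(C)O | target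

Total step count: 12. Longest linear sequence: 12 steps (from 1).

Steps most likely to fail

1. Step 11 (Proposed new method). The chelated, α-oxygenated secondary organocopper may be too unreactive towards unactivated propyne. It may also lose configuration or suffer 1,2-carbamoyl migration on warming. The alkenylcopper may be too weakly nucleophilic for the acyl shift. Fallback, known chemistry, setting out from 14 and rejoining at 24: Dess–Martin oxidation of the primary alcohol of 14 should give the β,γ-unsaturated aldehyde F1, used at once. Catalytic asymmetric Nozaki–Hiyama–Kishi coupling of F1 with ethyl (Z)-3-iodobut-2-enoate (CrCl2, NiCl2, chiral sulfonamide ligand, Mn, TMSCl) forms the C4–C5 bond under ligand control. The Z-γ-hydroxy ester lactonises to the acetal-protected butenolide F2. AcOH/THF/H2O then hydrolyses the acetal of F2 to 24.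

2. Step 8. Methylaluminium species may ionise the lactol methyl acetal and transfer methyl to the oxocarbenium ion faster than the alkyne is carbometalated. Fallback, setting out from 11 and rejoining at 14: copper-catalysed syn-methylboration of the alkyne (B2pin2, MeI, CuCl, Xantphos, NaOt-Bu) should give the (E)-alkenylboronate F3 under basic, Lewis-acid-free conditions. Suzuki–Miyaura coupling of F3 with ethyl bromoacetate (Pd(OAc)2, P(o-tol)3, K3PO4) gives the β,γ-unsaturated ester F4. LiAlH4 reduction of F4 returns 14.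

3. Step 3. The 6α-alkoxy radical may fragment (β-scission of C5–C6) or revert to alcohol and 6-ketone by disproportionation, and electrophilic nitrosation of the exocyclic alkene may erode the preceding nitrite formation. Fallback, setting out from 2 and rejoining at 10: the alkene is first masked by epoxidation (m-CPBA, NaHCO3) to the 8α,17-epoxy alcohol F5. A hypoiodite reaction with excess reagent (Pb(OAc)4, I2, CaCO3, hν, cyclohexane) functionalises the 4α-methyl group twice, via the 18-iodo-6α-ol, to the 18-iodo-6α,18-ether. Methanolysis (MeOH, Ag2CO3) gives the epoxy ketone acetal F6. Alkyne formation from F6 as in step 5 then gives 10.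

Further compounds
F1 | step 11 | (13E)-6α,18-epoxy-15-(formylmethyl)-8α-hydroxy-18-methoxylabd-13-ene (β,γ-unsaturated aldehyde) | O=CC/C=C(\C)CC[C@@H]1[C@@]2(C)CCC[C@@](C)(C3OC)[C@@H]2[C@@H](O3)C[C@@]1(C)O
F2 | step 11 | (13E)-6α,18-epoxy-18-methoxy-15-[(2R)-3-methyl-5-oxo-2,5-dihydrofuran-2-yl]labd-13-en-8α-ol | CC1=CC(=O)O[C@@H]1C/C=C(\C)CC[C@@H]1[C@@]2(C)CCC[C@@](C)(C3OC)[C@@H]2[C@@H](O3)C[C@@]1(C)O
F3 | step 8 | (13E)-14-(4,4,5,5-tetramethyl-1,3,2-dioxaborolan-2-yl)-6α,18-epoxy-18-methoxy-15-norlabd-13-en-8α-ol | CC1(C)OB(OC1(C)C)/C=C(\C)CC[C@@H]1[C@@]2(C)CCC[C@@](C)(C3OC)[C@@H]2[C@@H](O3)C[C@@]1(C)O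
F4 | step 8 | ethyl ester of (13E)-6α,18-epoxy-8α-hydroxy-18-methoxylabd-13-ene-15-carboxylic acid | CCOC(=O)C/C=C(\C)CC[C@@H]1[C@@]2(C)CCC[C@@](C)(C3OC)[C@@H]2[C@@H](O3)C[C@@]1(C)O
F5 | step 3 | 8α,17-epoxy-6α-hydroxy-14,15-dinorlabdan-13-one | CC(=O)CC[C@@H]1[C@@]2(C)CCCC(C)(C)[C@@H]2[C@@H](O)C[C@@]1(C3)O3
F6 | step 3 | 6α,18:8α,17-diepoxy-18-methoxy-14,15-dinorlabdan-13-one | CC(=O)CC[C@@H]1[C@@]2(C)CCC[C@@](C)(C3OC)[C@@H]2[C@@H](O3)C[C@@]1(C4)O4
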